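**Retrosynthetic overview**

1. Target ⇒ acid hydrolysis of 1‑O‑(3,4‑di‑O‑acetylcaffeoyl)‑3,4‑O‑isopropylidene‑1,5‑quinide 17 ⇒ acylation of the only free (tertiary, C1) hydroxyl of quinide acetonide 13 with acid chloride 16 (from caffeic acid).
2. 13 ⇒ ring contraction of the cycloheptane‑1,2‑dione 10: fluoride frees O5, a transannular hemiketal forms, and a 1,2‑shift (benzilic ester / α‑ketol type) gives the cyclohexane, the quaternary C1 stereocentre, the carboxyl oxidation level, the γ‑lactone and the free C1–OH in one operation.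
3. Enabling feature: in the quinate the C5 oxygen is γ to the carboxyl carbon (ring O5–C5–C6–C1–C7, the five‑membered lactone of quinide). In the cycloheptane‑1,2‑dione this oxygen lies 1,4 across the ring from the distal carbonyl, so one five‑membered hemiketal decides which C=O becomes the carboxyl and on which face, i.e. the C1 configuration.
4. 10 ⇐ cycloheptene 8 (dihydroxylation, double oxidation) ⇐ ring‑closing metathesis of diene 7 ⇐ 2‑deoxy‑L‑ribose 1 (quinate C3 and C4 from the sugar, C5 by reagent‑controlled allylboration).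
5. Ring order: dioxolane (step 1) → cycloheptene (step 6) → oxolane hemiketal, then cyclohexane with γ‑lactone (step 9); the arene comes with caffeic acid.

Key step: step 9

Remark: 2‑deoxy‑L‑ribose is written as its pyranose lactol with the anomeric centre unassigned, and diol 9 is carried as the mixture of its two cis‑diol diastereomers, because both new centres become carbonyl carbons in step 8. Quinate numbering is used for the target (C1 quaternary, C3/C4 cis‑diol, C5, C7 carboxyl); fused numbering is used for 8–12.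

**Step 1**
Reactants: 1 2‑deoxy‑L‑ribose (2‑deoxy‑L‑erythro‑pentopyranose)
Product: 2 2‑deoxy‑3,4‑O‑isopropylidene‑L‑erythro‑pentopyranose (anomers)
Conditions: 2‑methoxypropene, PPTS (cat.), EtOAc, rt
Reagents that add atoms: 2‑methoxypropene COC(C)=C
Why: Kinetic acetalisation by mixed‑ketal transfer from the enol ether should take the only cis‑vicinal diol of the pyranose (O3/O4) and leave the anomeric hydroxyl free, with no stereocentre touched.

**Step 2**
Reactants: 2 2‑deoxy‑3,4‑O‑isopropylidene‑L‑erythro‑pentopyranose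
Product: 3 [(4S,5R)‑2,2‑dimethyl‑5‑(prop‑2‑en‑1‑yl)‑1,3‑dioxolan‑4‑yl]methanol
Conditions: Ph3PCH3Br, KOtBu, THF, 0 °C → reflux
Reagents that add atoms: methyltriphenylphosphonium bromide C[P+](c1ccccc1)(c1ccccc1)c1ccccc1.[Br-]
Why: Wittig methylenation of the open‑chain aldehyde tautomer of the lactol is a standard olefination of 2‑deoxy sugar lactols, which carry no 2‑oxygen that could eliminate or epimerise.

**Step 3**
Reactants: 3 [(4S,5R)‑2,2‑dimethyl‑5‑(prop‑2‑en‑1‑yl)‑1,3‑dioxolan‑4‑yl]methanol
Product: 4 (4R,5R)‑2,2‑dimethyl‑5‑(prop‑2‑en‑1‑yl)‑1,3‑dioxolane‑4‑carbaldehyde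
Conditions: (COCl)2, DMSO, CH2Cl2, −78 °C; Et3N, −78 → −30 °C; used crude
Reagents that add atoms: none
Why: Swern oxidation of the primary alcohol at low temperature, with immediate use of the aldehyde, should keep the α‑oxygenated cis‑dioxolane centre from epimerising.

**Step 4**
Reactants: 4 (4R,5R)‑2,2‑dimethyl‑5‑(prop‑2‑en‑1‑yl)‑1,3‑dioxolane‑4‑carbaldehyde
Product: 6 (1R)‑1‑[(4S,5R)‑2,2‑dimethyl‑5‑(prop‑2‑en‑1‑yl)‑1,3‑dioxolan‑4‑yl]but‑3‑en‑1‑ol, via borinate ester 5 (not isolated)
Conditions: (+)‑Ipc2BOMe [(−)‑α‑pinene series], allylMgBr, Et2O, 0 °C → rt; then 4, −78 °C; then NaOH, H2O2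
Reagents that add atoms: allylmagnesium bromide C=CC[Mg]Br, which delivers the allyl group through B‑allylbis(isopinocampheyl)borane made in the flask, C=CCB([C@H]1C[C@H]2C[C@@H]([C@@H]1C)C2(C)C)[C@H]1C[C@H]2C[C@@H]([C@@H]1C)C2(C)C
Why: Brown asymmetric allylboration through a closed Zimmerman–Traxler chair should add the allyl group to the Re face of the aldehyde and set the (R)‑carbinol (future C5 of the quinate) by reagent control, against the Felkin–Anh preference of the α‑alkoxy aldehyde.

**Step 5**
Reactants: 6 (1R)‑1‑[(4S,5R)‑2,2‑dimethyl‑5‑(prop‑2‑en‑1‑yl)‑1,3‑dioxolan‑4‑yl]but‑3‑en‑1‑ol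
Product: 7 triethyl{[(1R)‑1‑[(4R,5R)‑2,2‑dimethyl‑5‑(prop‑2‑en‑1‑yl)‑1,3‑dioxolan‑4‑yl]but‑3‑en‑1‑yl]oxy}silane
Conditions: TESCl, imidazole, DMF, 0 °C → rt
Reagents that add atoms: chlorotriethylsilane CC[Si](Cl)(CC)CC
Why: Standard silylation of the secondary alcohol installs a group that should survive metathesis, osmylation and activated‑DMSO oxidation and still be cleaved by fluoride at low temperature to trigger step 9.

**Step 6**
Reactants: 7 triethylsilyl ether of 6
Product: 8 (3aR,4R,8aR)‑2,2‑dimethyl‑4‑(triethylsilyloxy)‑4,5,8,8a‑tetrahydro‑3aH‑cyclohepta[d][1,3]dioxole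
Conditions: Grubbs II (5 mol %), CH2Cl2 (5 mM), 40 °C
Reagents that add atoms: none
Why: Ring‑closing metathesis of the 1,8‑diene should close the cycloheptene readily because the cis‑dioxolane holds both alkenyl arms on one face.

**Step 7**
Reactants: 8 (3aR,4R,8aR)‑2,2‑dimethyl‑4‑(triethylsilyloxy)‑4,5,8,8a‑tetrahydro‑3aH‑cyclohepta[d][1,3]dioxole
Product: 9 (3aR,4R,8aR)‑2,2‑dimethyl‑4‑(triethylsilyloxy)hexahydro‑3aH‑cyclohepta[d][1,3]dioxole‑6,7‑diol (cis‑diol, two diastereomers)
Conditions: OsO4 (cat.), NMO, acetone/H2O, rt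
Reagents that add atoms: osmium tetroxide O=[Os](=O)(=O)=O (catalytic oxygen carrier); N‑methylmorpholine N‑oxide C[N+]1([O-])CCOCC1; water O
Why: Upjohn syn‑dihydroxylation of the isolated cis‑alkene needs no facial selectivity, since both new carbinol centres become carbonyls in step 8.

**Step 8**
Reactants: 9 the cis‑6,7‑diol
Product: 10 (3aR,4R,8aR)‑2,2‑dimethyl‑4‑(triethylsilyloxy)tetrahydro‑3aH‑cyclohepta[d][1,3]dioxole‑6,7‑dione
Conditions: DMSO, TFAA, CH2Cl2, −78 °C; Et3N, −78 → 0 °C; used crude
Reagents that add atoms: none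
Why: Swern‑type double oxidation with trifluoroacetic anhydride activation is the usual way to take a vic‑diol to the 1,2‑dione without C–C cleavage, and short, cold contact with the amine should limit β‑elimination of the flanking oxygens.

**Step 9**
Reactants: 10 (3aR,4R,8aR)‑2,2‑dimethyl‑4‑(triethylsilyloxy)tetrahydro‑3aH‑cyclohepta[d][1,3]dioxole‑6,7‑dione
Product: 13 3,4‑O‑isopropylidene‑1,5‑quinide (γ‑lactone acetonide of quinic acid), via hydroxy‑dione alkoxide 11 (not isolated), via bridged hemiketal alkoxide 12 (not isolated)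
Conditions: TASF, THF–DMF, −40 → 0 °C; then AcOH
Reagents that add atoms: none
Why: Proposed new method: fluoride unmasks the C4 alkoxide (the future O5), which adds across the ring to the distal carbonyl C7 to give the 8‑oxabicyclo[3.2.1]octane hemiketal alkoxide 12, and the C7–C8 ring bond then shifts to the neighbouring ketone carbon C6, so that C7 becomes the lactone carbonyl, C6 becomes C1 of the quinate as a tertiary alkoxide and the cycloheptane contracts to the cyclohexane. The closest known reaction types are the alkoxide‑induced benzilic ester rearrangement of 1,2‑diketones and the base‑induced α‑ketol rearrangement of bridgehead hydroxy ketones in bicyclo[3.2.1]octanes; what is new is the transannular delivery of the alkoxide within a cycloheptane‑1,2‑dione. The oxolane closes by 5‑exo‑trig hemiketalisation and survives as the γ‑lactone ring, and the cyclohexane closes by the suprafacial 1,2‑alkyl shift through a three‑centre transition state (formally 3‑exo‑trig on the ketone), for which the bridgehead C–C bond lies well out of the carbonyl plane. The only new stereocentre, C1, is set by the one‑atom oxygen tether, since the carboxyl carbon can only end cis to O5 (fixed in step 4), which places the C1 oxygen cis to the acetonide oxygens as in quinic acid. The step needs addition of the right oxygen to the right carbonyl and a shift that outruns E1cB loss of the β‑oxygens and retro‑aldol opening: the acetonide masks the other two hydroxyls, attack on the proximal C6 would give an oxetane, and hemiketalisation removes the carbonyl that acidifies the CH2 next to the acetonide while it ties O5 up as an ether. The driving force is the conversion of a ketone and a hemiketal alkoxide into an ester and a tertiary alkoxide, which should make the shift irreversible.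

**Step 10**
Reactants: 14 caffeic acid
Product: 15 3,4‑di‑O‑acetylcaffeic acid
Conditions: Ac2O, pyridine, DMAP (cat.), rt; aqueous work‑up
Reagents that add atoms: acetic anhydride CC(=O)OC(C)=O
Why: Standard acetylation of both phenols (any mixed anhydride at the carboxyl is hydrolysed on work‑up) protects the catechol from acylation and oxidation in the next two steps.

**Step 11**
Reactants: 15 3,4‑di‑O‑acetylcaffeic acid
Product: 16 3,4‑di‑O‑acetylcaffeoyl chloride
Conditions: (COCl)2, DMF (cat.), CH2Cl2, 0 °C → rt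
Reagents that add atoms: oxalyl chloride ClC(=O)C(Cl)=O
Why: Vilsmeier‑catalysed conversion of the acid into its chloride should leave the aryl acetates and the E‑alkene untouched.

**Step 12**
Reactants: 13 3,4‑O‑isopropylidene‑1,5‑quinide; 16 3,4‑di‑O‑acetylcaffeoyl chloride
Product: 17 1‑O‑(3,4‑di‑O‑acetylcaffeoyl)‑3,4‑O‑isopropylidene‑1,5‑quinide
Conditions: DMAP, pyridine, CH2Cl2, rt
Reagents that add atoms: none
Why: DMAP‑catalysed acylation with an acid chloride should esterify the tertiary C1 hydroxyl, the only free hydroxyl of 13, with retention at C1 because only the O–acyl bond is formed.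

**Step 13**
Reactants: 17 1‑O‑(3,4‑di‑O‑acetylcaffeoyl)‑3,4‑O‑isopropylidene‑1,5‑quinide
Product: 18 1‑O‑caffeoylquinic acid
Conditions: 1 M HCl (aq), THF, rt
Reagents that add atoms: water O
Why: Acid hydrolysis should cleave the acetonide, both aryl acetates and the strained bicyclic γ‑lactone, while the hindered tertiary cinnamate survives and acid avoids the acyl migration that base would promote.

**Compound list**

1 | 2‑deoxy‑L‑ribose (2‑deoxy‑L‑erythro‑pentopyranose) | OC1C[C@@H](O)[C@@H](O)CO1 | starting material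
2 | 2‑deoxy‑3,4‑O‑isopropylidene‑L‑erythro‑pentopyranose | OC1C[C@@H](OC2(C)C)[C@@H](O2)CO1 | intermediate
3 | [(4S,5R)‑2,2‑dimethyl‑5‑(prop‑2‑en‑1‑yl)‑1,3‑dioxolan‑4‑yl]methanol | C=CC[C@@H](OC1(C)C)[C@@H](O1)CO | intermediate
4 | (4R,5R)‑2,2‑dimethyl‑5‑(prop‑2‑en‑1‑yl)‑1,3‑dioxolane‑4‑carbaldehyde | C=CC[C@@H](OC1(C)C)[C@@H](O1)C=O | intermediate
5 | bis(isopinocampheyl)borinate of alcohol 6 | C=CC[C@@H](OC1(C)C)[C@@H](O1)[C@H](OB([C@H]2C[C@H]3C[C@@H]([C@@H]2C)C3(C)C)[C@H]2C[C@H]3C[C@@H]([C@@H]2C)C3(C)C)CC=C | intermediate (not isolated)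
6 | (1R)‑1‑[(4S,5R)‑2,2‑dimethyl‑5‑(prop‑2‑en‑1‑yl)‑1,3‑dioxolan‑4‑yl]but‑3‑en‑1‑ol | C=CC[C@@H](OC1(C)C)[C@@H](O1)[C@H](O)CC=C | intermediate
7 | triethylsilyl ether of 6 | C=CC[C@@H](OC1(C)C)[C@@H](O1)[C@H](O[Si](CC)(CC)CC)CC=C | intermediate
8 | (3aR,4R,8aR)‑2,2‑dimethyl‑4‑(triethylsilyloxy)‑4,5,8,8a‑tetrahydro‑3aH‑cyclohepta[d][1,3]dioxole (cis‑fused acetonide, silyloxy group trans to the adjacent acetonide oxygen) | C1=CC[C@@H](OC2(C)C)[C@@H](O2)[C@H](O[Si](CC)(CC)CC)C1 | intermediate
9 | (3aR,4R,8aR)‑2,2‑dimethyl‑4‑(triethylsilyloxy)hexahydro‑3aH‑cyclohepta[d][1,3]dioxole‑6,7‑diol (cis‑diol, both diastereomers) | OC1C(O)C[C@@H](OC2(C)C)[C@@H](O2)[C@H](O[Si](CC)(CC)CC)C1 | intermediate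
10 | (3aR,4R,8aR)‑2,2‑dimethyl‑4‑(triethylsilyloxy)tetrahydro‑3aH‑cyclohepta[d][1,3]dioxole‑6,7‑dione | O=C1C(=O)C[C@@H](OC2(C)C)[C@@H](O2)[C@H](O[Si](CC)(CC)CC)C1 | intermediate
11 | (3aS,4R,8aR)‑4‑hydroxy‑2,2‑dimethyltetrahydro‑3aH‑cyclohepta[d][1,3]dioxole‑6,7‑dione (present as its alkoxide) | O=C1C(=O)C[C@@H](OC2(C)C)[C@@H](O2)[C@H](O)C1 | intermediate (not isolated)
12 | bridged hemiketal of 11: 8‑oxabicyclo[3.2.1]octan‑6‑one with bridgehead OH at C5 and 2,3‑O‑isopropylidene (present as its alkoxide) | O=C1[C@](O)(O3)C[C@@H](OC2(C)C)[C@@H](O2)[C@H]3C1 | intermediate (not isolated)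
13 | 3,4‑O‑isopropylidene‑1,5‑quinide | O[C@@]1(C(=O)O3)C[C@@H](OC2(C)C)[C@@H](O2)[C@H]3C1 | intermediate
14 | caffeic acid | OC(=O)/C=C/c1ccc(O)c(O)c1 | starting material
15 | 3,4‑di‑O‑acetylcaffeic acid | CC(=O)Oc1ccc(/C=C/C(O)=O)cc1OC(C)=O | intermediate
16 | 3,4‑di‑O‑acetylcaffeoyl chloride | CC(=O)Oc1ccc(/C=C/C(Cl)=O)cc1OC(C)=O | intermediate
17 | 1‑O‑(3,4‑di‑O‑acetylcaffeoyl)‑3,4‑O‑isopropylidene‑1,5‑quinide | CC(=O)Oc1ccc(/C=C/C(=O)O[C@@]2(C(=O)O4)C[C@@H](OC3(C)C)[C@@H](O3)[C@H]4C2)cc1OC(C)=O | intermediate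
18 | 1‑O‑caffeoylquinic acid | O=C(/C=C/c1ccc(O)c(O)c1)O[C@]1(C(=O)O)C[C@@H](O)[C@H](O)[C@H](O)C1 | target

**Step count**

Total: 13 steps. Longest linear sequence: 11 steps (steps 1–9, 12, 13); steps 10–11 are the side branch.

**Steps most likely to fail**

1. Step 9 (Proposed new method). After desilylation the dione may enolise and lose a β‑oxygen by E1cB, or the β‑alkoxide ketone may open by retro‑aldol, before the hemiketal alkoxide rearranges. The fallback uses known chemistry, sets out from 10 and returns at 13. Classical benzilic acid rearrangement of the cyclic 1,2‑dione with external hydroxide (KOH, aqueous dioxane, 0 °C) should give the ring‑contracted α‑hydroxy acids 3,4‑O‑isopropylidene‑5‑O‑triethylsilylquinic acid F1 and its C1 epimer F2. HF·pyridine in THF should desilylate them to 3,4‑O‑isopropylidenequinic acid F3 and its C1 epimer F4. TsOH (cat.) in acetone/2,2‑dimethoxypropane at reflux should then lactonise only F3, whose carboxyl is cis to O5, to 13; F4 cannot close a γ‑lactone and is removed by bicarbonate extraction. The price is that C1 is no longer controlled by a tether.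

2. Step 4. The reagent must override the Felkin–Anh preference of the α‑alkoxy aldehyde, so poor facial selectivity is the risk; the wrong epimer would carry the wrong C5 configuration into the ring contraction. The fallback sets out from 4 and returns at 6. Substrate‑controlled allylation (Zn, allyl bromide, THF/aq. NH4Cl) should give mainly the Felkin product, the (1S)‑epimer of 6, F5. Mitsunobu inversion (4‑nitrobenzoic acid, PPh3, DIAD, THF) should give the (1R)‑4‑nitrobenzoate F6, and K2CO3/MeOH should release 6.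

3. Step 8. During the amine‑mediated collapse of the double alkoxysulfonium intermediate, β‑elimination of silanol or of the acetonide oxygen, or enolisation‑driven decomposition of the dione, may compete. The fallback sets out from 9 and returns at 10 without amine base. The stannylene acetal (Bu2SnO, toluene, reflux) oxidised with NBS (CHCl3, rt) should give the regioisomeric α‑hydroxy ketones, the 7‑hydroxy‑6‑ketone F7 and the 6‑hydroxy‑7‑ketone F8. Dess–Martin periodinane (NaHCO3, CH2Cl2) should take both to 10.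

**Further compounds**

F1 | step 9 | 3,4‑O‑isopropylidene‑5‑O‑triethylsilylquinic acid | O[C@@]1(C(O)=O)C[C@@H](OC2(C)C)[C@@H](O2)[C@H](O[Si](CC)(CC)CC)C1
F2 | step 9 | C1 epimer of 3,4‑O‑isopropylidene‑5‑O‑triethylsilylquinic acid | O[C@]1(C(O)=O)C[C@@H](OC2(C)C)[C@@H](O2)[C@H](O[Si](CC)(CC)CC)C1
F3 | step 9 | 3,4‑O‑isopropylidenequinic acid | O[C@@]1(C(O)=O)C[C@@H](OC2(C)C)[C@@H](O2)[C@H](O)C1
F4 | step 9 | C1 epimer of 3,4‑O‑isopropylidenequinic acid | O[C@]1(C(O)=O)C[C@@H](OC2(C)C)[C@@H](O2)[C@H](O)C1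
F5 | step 4 | (1S)‑1‑[(4S,5R)‑2,2‑dimethyl‑5‑(prop‑2‑en‑1‑yl)‑1,3‑dioxolan‑4‑yl]but‑3‑en‑1‑ol | C=CC[C@@H](OC1(C)C)[C@@H](O1)[C@@H](O)CC=C
F6 | step 4 | 4‑nitrobenzoate of alcohol 6 (1R) | C=CC[C@@H](OC1(C)C)[C@@H](O1)[C@H](OC(=O)c2ccc(cc2)[N+](=O)[O-])CC=C
F7 | step 8 | 7‑hydroxy‑6‑ketone derived from diol 9 (carbinol centre unassigned) | O=C1C(O)C[C@@H](OC2(C)C)[C@@H](O2)[C@H](O[Si](CC)(CC)CC)C1
F8 | step 8 | 6‑hydroxy‑7‑ketone derived from diol 9 (carbinol centre unassigned) | OC1C(=O)C[C@@H](OC2(C)C)[C@@H](O2)[C@H](O[Si](CC)(CC)CC)C1
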